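**Strategy.** Ring A is disconnected at C4a–C5 only. Its C8–C7–C6–C5 segment is read as a prenylated acetoacetyl chain hung from C8a, which is already the enol-ether carbon of an intact, enantiopure ring C, a (2S)-2-aryl-2,3-dihydro-4H-pyran-4-one; the acid terminus is masked as an acetone dioxinone. Heating releases an acylketene that acylates the vinylogous-ester α-carbon C4a, closing ring A and aromatising to the target with both phenols free, the 8-prenyl position fixed and C2 untouched. Precursor 15 comes from a dioxinone-derived methyl ketone dianion and an (S)-β-silyloxy Weinreb amide set by asymmetric transfer hydrogenation, followed by mild cyclodehydration.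

Key step: step 9

Remarks on the chemistry:
- Flavanone numbering (O1, C2–C8a) is used for ring atoms throughout, also in their precursors.
- The carbon that becomes C8 is stereogenic in 11–17 and is carried as a mixture of epimers (15 may also hold some exocyclic enol-ether tautomer). This is irrelevant because that carbon becomes aromatic.
- The sense of step 3 is assumed to follow the acetophenone model for the (S,S)-catalyst. It would be checked on 6 (Mosher esters) before material is carried forward; the (R,R)-catalyst is the mirror option.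
- The 4'-O-prenyl ether is installed first on purpose: a free 4'-phenol next to C2 would open ring C through a quinone methide under any base.

Step 1
Reactants: 1 methyl 4-hydroxybenzoate; 2 prenyl bromide (1-bromo-3-methylbut-2-ene)
Product: 3 methyl 4-[(3-methylbut-2-en-1-yl)oxy]benzoate
Conditions: K2CO3, acetone, reflux
Reagents that add atoms: none
Why: Williamson ether synthesis, in which the phenoxide displaces bromide at the primary allylic carbon (SN2) while the methyl ester is inert to carbonate in acetone.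

Step 2
Reactants: 3 methyl 4-[(3-methylbut-2-en-1-yl)oxy]benzoate; 4 N-methoxy-N-methylacetamide
Product: 5 N-methoxy-N-methyl-3-{4-[(3-methylbut-2-en-1-yl)oxy]phenyl}-3-oxopropanamide
Conditions: 4, LDA (2.2 equiv), THF, −78 °C; then 3, −78 → −20 °C; AcOH
Reagents that add atoms: none
Why: Crossed Claisen condensation of an amide lithium enolate with a non-enolisable aryl ester, in which the second equivalent of enolate deprotonates the β-keto amide as it forms and so shields the new ketone from further addition.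

Step 3
Reactants: 5 N-methoxy-N-methyl-3-{4-[(3-methylbut-2-en-1-yl)oxy]phenyl}-3-oxopropanamide
Product: 6 (3S)-3-hydroxy-N-methoxy-N-methyl-3-{4-[(3-methylbut-2-en-1-yl)oxy]phenyl}propanamide
Conditions: RuCl(p-cymene)[(S,S)-TsDPEN] (1 mol %), HCO2H/Et3N (5:2), EtOAc, 30 °C
Reagents that add atoms: none
Why: Noyori–Ikariya asymmetric transfer hydrogenation of an aryl ketone, in which the outer-sphere Ru–H/N–H catalyst ignores both trisubstituted alkenes and the (S,S)-ligand, through the CH–π contact between its η6-arene and the aryl group, delivers hydride to the Re face to set the (S)-carbinol that becomes C2.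

Step 4
Reactants: 6 (3S)-3-hydroxy-N-methoxy-N-methyl-3-{4-[(3-methylbut-2-en-1-yl)oxy]phenyl}propanamide
Product: 7 (3S)-3-[(tert-butyldimethylsilyl)oxy]-N-methoxy-N-methyl-3-{4-[(3-methylbut-2-en-1-yl)oxy]phenyl}propanamide
Conditions: TBSCl, imidazole, DMF, rt
Reagents that add atoms: tert-butyldimethylsilyl chloride, CC(C)(C)[Si](C)(C)Cl
Why: Corey silylation of the only hydroxyl group via the N-silylimidazolium ion, which leaves the stereocentre untouched and removes the acidic proton before the dianion chemistry.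

Step 5
Reactants: 8 2,2,6-trimethyl-4H-1,3-dioxin-4-one; 2 prenyl bromide
Product: 9 2,2-dimethyl-6-(4-methylpent-3-en-1-yl)-4H-1,3-dioxin-4-one
Conditions: LDA, THF/DMPU, −78 °C; then 2, −78 → −40 °C
Reagents that add atoms: none
Why: γ-Alkylation of the extended lithium dienolate of the dioxinone (vinylogous enolate alkylation), in which the polar co-solvent directs the soft allylic bromide to the γ-carbon and SN2 attack at the primary terminus keeps the prenyl unit linear.

Step 6
Reactants: 9 2,2-dimethyl-6-(4-methylpent-3-en-1-yl)-4H-1,3-dioxin-4-one; 10 acetyl chloride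
Product: 11 2,2-dimethyl-6-(6-methyl-2-oxohept-5-en-3-yl)-4H-1,3-dioxin-4-one (racemic)
Conditions: LiHMDS, THF, −78 °C; then 10 (0.5 equiv per dienolate), −78 °C; AcOH; excess 9 recovered
Reagents that add atoms: none
Why: γ-C-Acylation of the dioxinone dienolate by an acid chloride (vinylogous Claisen acylation), in which the more acidic keto-dioxinone is deprotonated at once by the second equivalent of dienolate and is thereby protected from a second acylation.

Step 7
Reactants: 11 2,2-dimethyl-6-(6-methyl-2-oxohept-5-en-3-yl)-4H-1,3-dioxin-4-one; 7 (3S)-3-[(tert-butyldimethylsilyl)oxy]-N-methoxy-N-methyl-3-{4-[(3-methylbut-2-en-1-yl)oxy]phenyl}propanamide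
Product: 12 6-[(10S)-10-[(tert-butyldimethylsilyl)oxy]-2-methyl-10-{4-[(3-methylbut-2-en-1-yl)oxy]phenyl}-6,8-dioxodec-2-en-5-yl]-2,2-dimethyl-4H-1,3-dioxin-4-one
Conditions: 11 (1.5 equiv), LDA (2.1 equiv per 11), THF, −78 → −40 °C; then 7, −78 → −30 °C; AcOH, pH 7 buffer; crude 12 used directly
Reagents that add atoms: none
Why: Weinreb ketone synthesis with a 1,3-dianion, in which the last-formed methyl carbanion is the most nucleophilic site and the chelated tetrahedral intermediate survives until the quench, so neither over-addition nor proton exchange with the diketone occurs and the silyloxy stereocentre is not involved.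

Step 8
Reactants: 12 6-[(10S)-10-[(tert-butyldimethylsilyl)oxy]-2-methyl-10-{4-[(3-methylbut-2-en-1-yl)oxy]phenyl}-6,8-dioxodec-2-en-5-yl]-2,2-dimethyl-4H-1,3-dioxin-4-one
Product: 15 (2S)-6-[1-(2,2-dimethyl-4-oxo-4H-1,3-dioxin-6-yl)-4-methylpent-3-en-1-yl]-2-{4-[(3-methylbut-2-en-1-yl)oxy]phenyl}-2,3-dihydro-4H-pyran-4-one (both side-chain epimers), via δ-hydroxy-β-diketone 13 (not isolated), via cyclic hemiketal 14 (not isolated)
Conditions: HF·pyridine, pyridine, THF, 0 °C → rt; NaHCO3 wash; then PPTS (10 mol %), CH2Cl2, 4 Å MS, rt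
Reagents that add atoms: none
Why: Fluoride desilylation followed by acid-catalysed cyclodehydration of a δ-hydroxy-β-diketone (hemiketalisation, then β-elimination of water to the vinylogous ester), in which only the distal ketone can close a six-membered ring, the C2–O1 bond is never broken so 2S is retained, and buffered HF and PPTS are too weak to ionise the aryl prenyl ether, the benzylic C–O bond or the dioxinone.

Step 9
Reactants: 15 (2S)-6-[1-(2,2-dimethyl-4-oxo-4H-1,3-dioxin-6-yl)-4-methylpent-3-en-1-yl]-2-{4-[(3-methylbut-2-en-1-yl)oxy]phenyl}-2,3-dihydro-4H-pyran-4-one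
Product: 18 (2S)-5,7-dihydroxy-8-(3-methylbut-2-en-1-yl)-2-{4-[(3-methylbut-2-en-1-yl)oxy]phenyl}-2,3-dihydro-4H-chromen-4-one, via acylketene 16 (not isolated), via triketone tautomer 17 (not isolated)
Conditions: PhMe, 110 °C, 1 mM (slow addition of 15), Ar
Reagents that add atoms: none
Why: Proposed new method: retro-[4+2] loss of acetone from the dioxinone gives acylketene 16, whose ketene carbon is attacked by C5 of the dihydropyranone (the α-carbon of the vinylogous ester, future C4a), either directly or, after enolisation of the doubly activated C8–H, as a 6π-electrocyclisation of the resulting dienylketene; proton shifts then convert triketone 17 into the phloroglucinol. The closest known reactions are the thermal dioxinone-to-acylketene fragmentation with intramolecular capture, the Claisen-mode aromatisation of polyketo chains to acylphloroglucinols, and the dienylketene electrocyclisation that ends ketene-based benzannulations. Ring A closes in a 6-(enolendo)-exo-dig mode at the ketene carbonyl. No stereocentre is created: C2 is untouched because the medium is neutral and aprotic, so the base-mediated retro-oxa-Michael opening of the flavanone cannot operate, and the side-chain stereocentre of 15 vanishes on aromatisation. The step needs intramolecular C-acylation to beat ketene dimerisation and O-capture; the oxygen on C8a is already the ring-C ether and so cannot give the usual 2-pyranone by enol O-acylation, the C4 carbonyl oxygen cannot reach the ketene, and millimolar concentration with slow addition suppresses bimolecular paths, including capture by the phenols of 18.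

**Compound list**

1 | methyl 4-hydroxybenzoate | COC(=O)c1ccc(O)cc1 | starting material
2 | prenyl bromide (1-bromo-3-methylbut-2-ene) | CC(C)=CCBr | starting material
3 | methyl 4-[(3-methylbut-2-en-1-yl)oxy]benzoate | COC(=O)c1ccc(OCC=C(C)C)cc1 | intermediate
4 | N-methoxy-N-methylacetamide | CC(=O)N(C)OC | starting material
5 | N-methoxy-N-methyl-3-{4-[(3-methylbut-2-en-1-yl)oxy]phenyl}-3-oxopropanamide | CC(C)=CCOc1ccc(C(=O)CC(=O)N(C)OC)cc1 | intermediate
6 | (3S)-3-hydroxy-N-methoxy-N-methyl-3-{4-[(3-methylbut-2-en-1-yl)oxy]phenyl}propanamide | CC(C)=CCOc1ccc([C@@H](O)CC(=O)N(C)OC)cc1 | intermediate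
7 | (3S)-3-[(tert-butyldimethylsilyl)oxy]-N-methoxy-N-methyl-3-{4-[(3-methylbut-2-en-1-yl)oxy]phenyl}propanamide | CC(C)=CCOc1ccc([C@@H](O[Si](C)(C)C(C)(C)C)CC(=O)N(C)OC)cc1 | intermediate
8 | 2,2,6-trimethyl-4H-1,3-dioxin-4-one | CC1=CC(=O)OC(C)(C)O1 | starting material
9 | 2,2-dimethyl-6-(4-methylpent-3-en-1-yl)-4H-1,3-dioxin-4-one | CC(C)=CCCC1=CC(=O)OC(C)(C)O1 | intermediate
10 | acetyl chloride | CC(=O)Cl | starting material
11 | 2,2-dimethyl-6-(6-methyl-2-oxohept-5-en-3-yl)-4H-1,3-dioxin-4-one (racemic) | CC(=O)C(CC=C(C)C)C1=CC(=O)OC(C)(C)O1 | intermediate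
12 | 6-[(10S)-10-[(tert-butyldimethylsilyl)oxy]-2-methyl-10-{4-[(3-methylbut-2-en-1-yl)oxy]phenyl}-6,8-dioxodec-2-en-5-yl]-2,2-dimethyl-4H-1,3-dioxin-4-one (epimers at C5 of the chain) | CC(C)=CCOc1ccc([C@@H](O[Si](C)(C)C(C)(C)C)CC(=O)CC(=O)C(CC=C(C)C)C2=CC(=O)OC(C)(C)O2)cc1 | intermediate
13 | 6-[(10S)-10-hydroxy-2-methyl-10-{4-[(3-methylbut-2-en-1-yl)oxy]phenyl}-6,8-dioxodec-2-en-5-yl]-2,2-dimethyl-4H-1,3-dioxin-4-one (δ-hydroxy-β-diketone, not isolated) | CC(C)=CCOc1ccc([C@@H](O)CC(=O)CC(=O)C(CC=C(C)C)C2=CC(=O)OC(C)(C)O2)cc1 | intermediate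
14 | (2S)-6-[1-(2,2-dimethyl-4-oxo-4H-1,3-dioxin-6-yl)-4-methylpent-3-en-1-yl]-6-hydroxy-2-{4-[(3-methylbut-2-en-1-yl)oxy]phenyl}tetrahydro-4H-pyran-4-one (cyclic hemiketal, not isolated) | CC(C)=CCOc1ccc([C@@H]2CC(=O)CC(O)(C(CC=C(C)C)C3=CC(=O)OC(C)(C)O3)O2)cc1 | intermediate
15 | (2S)-6-[1-(2,2-dimethyl-4-oxo-4H-1,3-dioxin-6-yl)-4-methylpent-3-en-1-yl]-2-{4-[(3-methylbut-2-en-1-yl)oxy]phenyl}-2,3-dihydro-4H-pyran-4-one (both side-chain epimers) | CC(C)=CCOc1ccc([C@@H]2CC(=O)C=C(C(CC=C(C)C)C3=CC(=O)OC(C)(C)O3)O2)cc1 | intermediate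
16 | 7-methyl-4-[(2S)-2-{4-[(3-methylbut-2-en-1-yl)oxy]phenyl}-4-oxo-3,4-dihydro-2H-pyran-6-yl]-3-oxoocta-1,6-dien-1-one (acylketene, not isolated) | CC(C)=CCOc1ccc([C@@H]2CC(=O)C=C(C(CC=C(C)C)C(=O)C=C=O)O2)cc1 | intermediate
17 | (2S)-8-(3-methylbut-2-en-1-yl)-2-{4-[(3-methylbut-2-en-1-yl)oxy]phenyl}-2,3-dihydro-4H-chromene-4,5,7(6H,8H)-trione (triketone tautomer of 18, not isolated) | CC(C)=CCOc1ccc([C@@H]2CC(=O)C3=C(O2)C(CC=C(C)C)C(=O)CC3=O)cc1 | intermediate
18 | (2S)-5,7-dihydroxy-8-(3-methylbut-2-en-1-yl)-2-{4-[(3-methylbut-2-en-1-yl)oxy]phenyl}-2,3-dihydro-4H-chromen-4-one | CC(C)=CCOc1ccc([C@@H]2CC(=O)c3c(O)cc(O)c(CC=C(C)C)c3O2)cc1 | target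

**Step count.** Total: 9 steps. Longest linear sequence: 7 steps (1, 2, 3, 4, 7, 8, 9); the dioxinone branch (5, 6) joins at step 7.

**Steps most likely to fail**

Step 9 (ring A closure). The acylketene may be consumed before C4a attacks: by [4+2] dimerisation, by capture at O1 followed by cleavage of the benzylic C2–O1 bond, or by an ene-type reaction with the neighbouring prenyl alkene. The fallback brings ring A in ready-made and closes ring C last by known reactions; it sets out from prenyl bromide 2 and returns to the route at target 18.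
- Compound 2 alkylates commercial 4-hydroxyphenylboronic acid pinacol ester (K2CO3, acetone) to 2-{4-[(3-methylbut-2-en-1-yl)oxy]phenyl}-4,4,5,5-tetramethyl-1,3,2-dioxaborolane F1.
- Commercial 5,7-dihydroxychromone is silylated at the non-chelated 7-hydroxyl (TIPSCl, imidazole) to 5-hydroxy-7-[(triisopropylsilyl)oxy]-4H-chromen-4-one F2.
- The chelated 5-hydroxyl is etherified with 3-methylbut-2-en-1-ol under Mitsunobu conditions to 5-[(3-methylbut-2-en-1-yl)oxy]-7-[(triisopropylsilyl)oxy]-4H-chromen-4-one F3.
- A Eu(fod)3-catalysed para-Claisen–Cope rearrangement moves the prenyl group to C8 and gives 5-hydroxy-8-(3-methylbut-2-en-1-yl)-7-[(triisopropylsilyl)oxy]-4H-chromen-4-one F4, with the regiochemistry fixed.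
- Rhodium-catalysed asymmetric 1,4-addition of F1 to F4 (Hayashi–Miyaura reaction, with the bisphosphine enantiomer that delivers 2S) should give (2S)-5-hydroxy-8-(3-methylbut-2-en-1-yl)-2-{4-[(3-methylbut-2-en-1-yl)oxy]phenyl}-7-[(triisopropylsilyl)oxy]-2,3-dihydro-4H-chromen-4-one F5.
- Buffered fluoride (TBAF/AcOH, THF, 0 °C) frees the 7-hydroxyl to give 18.

Step 7 (fragment union). Proton transfer from the α-methylene of 7 to the dianion, followed by β-elimination of silanolate, or incomplete second deprotonation of the hindered enolate of 11, would leave the partners unjoined. The fallback changes the electrophile from an amide to an aldehyde; it sets out from 7 and returns at 12. DIBAL-H (THF, −78 °C) reduces 7 to (3S)-3-[(tert-butyldimethylsilyl)oxy]-3-{4-[(3-methylbut-2-en-1-yl)oxy]phenyl}propanal F6. Aldol addition of the same dianion of 11 at −78 °C gives 6-[(10S)-10-[(tert-butyldimethylsilyl)oxy]-8-hydroxy-2-methyl-10-{4-[(3-methylbut-2-en-1-yl)oxy]phenyl}-6-oxodec-2-en-5-yl]-2,2-dimethyl-4H-1,3-dioxin-4-one F7 as a diastereomer mixture. Dess–Martin periodinane (NaHCO3, CH2Cl2) oxidises the β-hydroxy ketone to 12.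

Step 5 (γ-prenylation). Alkylation may go to the α-carbon (C5 of the dioxinone) or twice at the γ-carbon, and the dienolate may self-condense on warming. The fallback inverts the order of the two bond formations; it sets out from 8 and returns at 11, so that 9 and step 6 are no longer needed. The dienolate of 8 is acetylated with 10 (LiHMDS, THF, −78 °C) to 2,2-dimethyl-6-(2-oxopropyl)-4H-1,3-dioxin-4-one F8. Its stabilised monoanion (K2CO3, acetone, rt) is then C-alkylated with 2 at the doubly activated methylene to give 11.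

**Further compounds**

F1 | step 9 | 2-{4-[(3-methylbut-2-en-1-yl)oxy]phenyl}-4,4,5,5-tetramethyl-1,3,2-dioxaborolane | CC(C)=CCOc1ccc(B2OC(C)(C)C(C)(C)O2)cc1
F2 | step 9 | 5-hydroxy-7-[(triisopropylsilyl)oxy]-4H-chromen-4-one | CC(C)[Si](Oc1cc(O)c2c(c1)occc2=O)(C(C)C)C(C)C
F3 | step 9 | 5-[(3-methylbut-2-en-1-yl)oxy]-7-[(triisopropylsilyl)oxy]-4H-chromen-4-one | CC(C)=CCOc1cc(O[Si](C(C)C)(C(C)C)C(C)C)cc2occc(=O)c12
F4 | step 9 | 5-hydroxy-8-(3-methylbut-2-en-1-yl)-7-[(triisopropylsilyl)oxy]-4H-chromen-4-one | CC(C)=CCc1c(O[Si](C(C)C)(C(C)C)C(C)C)cc(O)c2c(=O)ccoc12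
F5 | step 9 | (2S)-5-hydroxy-8-(3-methylbut-2-en-1-yl)-2-{4-[(3-methylbut-2-en-1-yl)oxy]phenyl}-7-[(triisopropylsilyl)oxy]-2,3-dihydro-4H-chromen-4-one | CC(C)=CCOc1ccc([C@@H]2CC(=O)c3c(O)cc(O[Si](C(C)C)(C(C)C)C(C)C)c(CC=C(C)C)c3O2)cc1
F6 | step 7 | (3S)-3-[(tert-butyldimethylsilyl)oxy]-3-{4-[(3-methylbut-2-en-1-yl)oxy]phenyl}propanal | CC(C)=CCOc1ccc([C@@H](O[Si](C)(C)C(C)(C)C)CC=O)cc1
F7 | step 7 | 6-[(10S)-10-[(tert-butyldimethylsilyl)oxy]-8-hydroxy-2-methyl-10-{4-[(3-methylbut-2-en-1-yl)oxy]phenyl}-6-oxodec-2-en-5-yl]-2,2-dimethyl-4H-1,3-dioxin-4-one | CC(C)=CCOc1ccc([C@@H](O[Si](C)(C)C(C)(C)C)CC(O)CC(=O)C(CC=C(C)C)C2=CC(=O)OC(C)(C)O2)cc1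
F8 | step 5 | 2,2-dimethyl-6-(2-oxopropyl)-4H-1,3-dioxin-4-one | CC(=O)CC1=CC(=O)OC(C)(C)O1
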